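## Retrosynthetic overview

1. The target (7) comes from epoxyquinone 6 by reduction of the C5 carbonyl (anti to the epoxide) with in-situ acetylation; 6 comes from epoxy monoketal 5 by ketal hydrolysis.
2. Epoxide 5 comes from quinone monoketal 4 by reagent-controlled asymmetric nucleophilic epoxidation. The ketal leaves only the farnesyl-bearing enone with a free β-CH, which fixes the regiochemistry.
3. Key step: 4 comes from phenol 3 by a one-pot double oxidative dearomatization (para C–H methoxylation, then ketalization) with PhI(OAc)2/MeOH.
4. Phenol 3 comes from m-cresol (1) and (2E,6E)-farnesyl bromide (2) by ortho C-farnesylation.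
5. Ring order: the carbocycle is the m-cresol ring (dearomatized in step 2); the oxirane is formed in step 3.

Assumptions (one line each):
- Commercial farnesyl bromide is used as the (2E,6E) isomer.
- L-(+)-DIPT is assumed to give the (1R,6S) epoxide; this sense is not established for this substrate, and D-(−)-DIPT is used instead if the first batch proves to be the antipode.

Ring numbering used for 5–7: 7-oxabicyclo[4.1.0]hept-3-en-2-one, with C1 = farnesyl-bearing epoxide carbon, C2 = ketone, C3 = CH=, C4 = C–Me, C5 = ketal / C=O / CH–OAc carbon, C6 = epoxide CH. "Farnesyl" means (2E,6E)-3,7,11-trimethyldodeca-2,6,10-trien-1-yl.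

## Route

**Step 1**
Reactants: 1, m-cresol (3-methylphenol); 2, (2E,6E)-farnesyl bromide
Product: 3, 2-farnesyl-5-methylphenol
Conditions: NaH (1.0 equiv), PhMe, 0 °C → rt; then 2 (0.9 equiv), rt, 16 h
Reagents that add atoms: none other than reactant 2, farnesyl bromide, BrC/C=C(\C)CC/C=C(\C)CCC=C(C)C
Why: Heterogeneous (Kornblum-type) ortho C-allylation of a sodium phenoxide in a non-polar solvent; the tight ion pair directs SN2 attack to the less hindered ortho carbon (C6, para to the methyl) with retention of the E,E geometry. No stereocenter is formed; the O-ether and 2,3-isomer are removed by chromatography, and the yield is expected to be modest.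

**Step 2 (key step)**
Reactants: 3, 2-farnesyl-5-methylphenol
Product: 4, 2-farnesyl-4,4-dimethoxy-5-methylcyclohexa-2,5-dien-1-one
Conditions: PhI(OAc)2 (2.3 equiv), dry MeOH, 0 °C → rt; NaHCO3 quench
Reagents that add atoms: methanol, CO (two OMe groups)
Why: Hypervalent-iodine oxidative dearomatization run twice in one pot. The first oxidation methoxylates the free para C–H and rearomatizes to the p-methoxyphenol; the second, faster oxidation of that phenol gives the quinone monoketal. The isolated farnesyl alkenes are inert to PhI(OAc)2 at 0 °C. No stereocenter is formed, but the two ring alkenes are now differentiated.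

**Step 3**
Reactants: 4, quinone monoketal
Product: 5, (1R,6S)-1-farnesyl-5,5-dimethoxy-4-methyl-7-oxabicyclo[4.1.0]hept-3-en-2-one
Conditions: Ph3COOH, NaHMDS, L-(+)-DIPT, 4 Å MS, PhMe, −65 °C
Reagents that add atoms: trityl hydroperoxide, OOC(c1ccccc1)(c1ccccc1)c1ccccc1 (epoxide O)
Why: Tartrate-mediated Weitz–Scheffer nucleophilic epoxidation. The peroxide anion can only add to the β-CH of the farnesyl-bearing enone, because the other β-carbon carries a methyl and the ketal; the chiral sodium tartrate–peroxide aggregate selects the enone face and sets both epoxide carbons (1R,6S) in one event. The electron-rich farnesyl alkenes do not react with a nucleophilic oxidant.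

**Step 4**
Reactants: 5, epoxy monoketal
Product: 6, (1R,6S)-1-farnesyl-4-methyl-7-oxabicyclo[4.1.0]hept-3-ene-2,5-dione
Conditions: montmorillonite K10, wet CH2Cl2, rt
Reagents that add atoms: water, O (carbonyl oxygen)
Why: Mild acid-catalysed dimethyl ketal hydrolysis on clay, which leaves the epoxide, enone and triene untouched. No stereocenter is affected.

**Step 5**
Reactants: 6, epoxyquinone
Product: 7, (1R,5R,6R)-5-acetoxy-1-farnesyl-4-methyl-7-oxabicyclo[4.1.0]hept-3-en-2-one (target)
Conditions: DIBAL-H (1.05 equiv), CH2Cl2, −78 °C; then pyridine, DMAP, Ac2O, −78 → 0 °C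
Reagents that add atoms: acetic anhydride, CC(=O)OC(C)=O
Why: Regio- and diastereoselective 1,2-reduction with in-situ acylation of the aluminium alkoxide (reductive acetylation). The C5 carbonyl is flanked only by the epoxide C–H, whereas the C2 carbonyl is next to the quaternary C1 and deactivated by the β-methyl, so hydride should add at C5. Attack anti to the epoxide oxygen gives the acetate cis to the oxirane (5R).

## Compound list

1 | m-cresol | Cc1cccc(O)c1 | starting material
2 | (2E,6E)-farnesyl bromide | BrC/C=C(\C)CC/C=C(\C)CCC=C(C)C | starting material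
3 | 2-farnesyl-5-methylphenol | Cc1ccc(C/C=C(\C)CC/C=C(\C)CCC=C(C)C)c(O)c1 | intermediate
4 | 2-farnesyl-4,4-dimethoxy-5-methylcyclohexa-2,5-dien-1-one | COC1(OC)C=C(C/C=C(\C)CC/C=C(\C)CCC=C(C)C)C(=O)C=C1C | intermediate
5 | (1R,6S)-1-farnesyl-5,5-dimethoxy-4-methyl-7-oxabicyclo[4.1.0]hept-3-en-2-one | COC1(OC)C(C)=CC(=O)[C@]2(C/C=C(\C)CC/C=C(\C)CCC=C(C)C)O[C@H]12 | intermediate
6 | (1R,6S)-1-farnesyl-4-methyl-7-oxabicyclo[4.1.0]hept-3-ene-2,5-dione | O=C1C(C)=CC(=O)[C@]2(C/C=C(\C)CC/C=C(\C)CCC=C(C)C)O[C@H]12 | intermediate
7 | (1R,5R,6R)-5-acetoxy-1-farnesyl-4-methyl-7-oxabicyclo[4.1.0]hept-3-en-2-one | CC(=O)O[C@@H]1C(C)=CC(=O)[C@]2(C/C=C(\C)CC/C=C(\C)CCC=C(C)C)O[C@H]12 | target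

## Summary

Total step count: 5. Longest linear sequence: 5.

Three steps most likely to fail, each with a fallback that changes the approach:

1. **Step 5 (regio- and facial selectivity of the reduction).** If regioselectivity is poor, reduce both carbonyls to the diol, acetylate the less hindered C5–OH selectively, and re-oxidize the C2 allylic alcohol (MnO2 or Dess–Martin). If the C5 epimer (trans to the epoxide) forms, isolate the alcohol and invert it directly to the acetate by Mitsunobu reaction with AcOH.
2. **Step 2 (double oxidative dearomatization; ortho-ketal or side-chain participation by-products).** Start instead from the pre-oxygenated arene: farnesylate 4-methoxy-3-methylphenol, so that a single PhI(OAc)2/MeOH oxidation of a p-methoxyphenol gives the same ketal 4.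
3. **Step 3 (ee and sense of the asymmetric epoxidation).** Use racemic Weitz–Scheffer epoxidation (t-BuOOH/DBU), carry the material through to the racemic epoxyquinol, and resolve by lipase-catalysed enantioselective acetylation (vinyl acetate), which gives the target acetate directly.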